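The constants used here come from no measurement; the flask was simulated.

If you charge 0.050 M of starting material into a solution whose target dissolves up to 41 mM, count before you trust any run.

    2 starting material → target (k1 = 26 L mol⁻¹ min⁻¹)
    crystals ⇌ target, rate k2*(cs2 - [target]) while solid is left; crystals form when [target] > cs2 (cs2 = 41 mM, k2 = 8.3 min⁻¹)
    starting material + protic impurity → quenched substrate (k3 = 65 L mol⁻¹ min⁻¹)
    target ⇌ isomer of the product (K4 = 0.75, k4 = 0.058 min⁻¹)

starting material 0.050 M; protic impurity 1.00 mM; time 8.0 min

- percentages count the starting material that a species holds: one target or crystals or isomer of the product counts as two
- target is meant together with its crystals
- for a step with 2 of a species take k times the square, and two of it per event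
- solid, in amounts per volume of the solution: crystals
- run time (flask): 8.0 min

- target and crystals together at 8.0 min, in percent of the starting material charged
- the change that raises the amount of target and crystals together at 8.0 min, in percent of the starting material charged most ("none" if none brings more than 2 percentage points) (noon / winter / none)
- amount of target and crystals together at 8.0 min, in percent of the starting material charged, after noon

- noon: doubling the solubility in step 2, all else as stated
- winter: doubling the dissolution coefficient of step 2, all else as stated

Put two numbers side by side: in this flask the charge is more than the solubility, which promises crystals, yet I expect none. Count per target. Two starting material go into each target, so this flask can give at most 25.0 mM of target. Divide by the solubility to get 0.610, the ceiling ratio, the most target a charge can give over the solubility. Take a ratio of 1 as the zero of the scale, where the ceiling just meets the solubility. This flask lies below that mark, so expect no crystals and nothing for step 2 to act on. Noon lowers the ratio to 0.305; winter leaves it alone. Expect no gain from either, and the same answer after noon as before. My reckoning stops there, without a figure for y.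

The forecast gives 69%, none and 69%, reasoning “so crystals never form and neither change to step 2 has any effect”. It takes about 24 mM of target at full conversion, where I take the bare 25.0 mM; the verdict on crystals is the same.

The simulation gives 68.9% at 8.0 min, best change none, with 0 percentage points from noon and 0 points from winter, and 68.9% after noon. This flask holds 0% crystals at 8.00 min, and the solubility makes no difference to the answer.

Now turn the verdict over with the neighbouring flask, charged with 0.20 M of starting material, its other charges and its time as before. Its ceiling is 100 mM, so its ratio is 2.44, above the mark: expect crystals there. With solid present in the neighbouring flask, expect dissolved target to sit near the solubility, which is the inverse of the ratio, 41.0% of the charge. The neighbouring flask reads 84.0% of target and crystals at 8.00 min, with 43.1% as crystals, so 40.9% stands dissolved as target.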